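## Retrosynthetic overview

1. Target 5 ⇒ benzylic C–O disconnection: water adds 1,6 to the exocyclic CH2 of 2-hydroxy-p-quinone methide 4.
2. 4 ⇒ tautomer of o-quinone 3 ⇒ two-electron oxidation of tribromo-4-methylcatechol 2. The net change is benzylic C–H to C–OH in one flask.
3. 2 ⇒ three C–Br disconnections: exhaustive electrophilic bromination of 4-methylcatechol 1.
4. No ring is formed. The benzene ring is bought with 1.

Assumption 1: the target has no stereocentre and is achiral, so there is no enantiomer to control.

Assumption 2: the route has only two steps. The risk list therefore names step 2 twice, for two independent failure modes, and step 1 once.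

## Route

Step 1
Reactants: 1 4-methylbenzene-1,2-diol (4-methylcatechol)
Product: 2 3,4,6-tribromo-5-methylbenzene-1,2-diol
Conditions: Br2 (3.1 equiv), AcOH, 15 °C to rt, 4 h
Reagents that add atoms: bromine, BrBr
Why: Exhaustive electrophilic aromatic bromination works because the two OH groups activate all three free ring positions, so there is no regiochemical choice, the acidic AcOH/HBr medium keeps the catechol from going to the quinone, and no stereocentre is formed.

Step 2
Reactants: 2 3,4,6-tribromo-5-methylbenzene-1,2-diol
Product: 5 3,4,6-tribromo-5-(hydroxymethyl)benzene-1,2-diol (2,3,6-tribromo-4,5-dihydroxybenzyl alcohol), via tribromo-methyl-o-benzoquinone 3 (not isolated), via hydroxy-p-quinone methide 4 (not isolated)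
Conditions: PhI(OAc)2 (1.0 equiv in MeCN, syringe pump over 4 h), NaOAc (5 equiv), MeCN/H2O 1:1, 0.03 M, N2, 40 °C, then 1 h
Reagents that add atoms: water, O
Why: Proposed new method: a redox-buffered benzylic C–H hydroxylation of a perhalogenated 4-methylcatechol, in which the trivalent iodine reagent oxidises 2 to o-quinone 3, acetate as general base removes a CH3 proton (vinylogous enolisation of the enone, made easier by three bromines) to give 2-hydroxy-p-quinone methide 4, and water adds 1,6 to the exocyclic CH2 with rearomatisation to form the benzylic C–O bond; the three bromines block the ring Michael additions and Diels–Alder dimerisation that normally consume 4-methyl-o-quinone, slow feeding of the oxidant keeps unreacted 2 in excess so that fast catechol/quinone exchange holds the harder-to-oxidise product 5 in its reduced form, adducts of 4 with acetate or phenoxide re-ionise and drain to the alcohol, and no stereocentre is formed; the closest known reaction types are the o-quinone to p-quinone methide isomerisation with hydration known for 4-alkylcatechols with longer side chains under enzymatic or periodate oxidation, and the Zincke–Auwers hydrolysis of polybrominated 4-hydroxybenzyl bromides through quinone methides.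

## Compound list

1 | 4-methylbenzene-1,2-diol (4-methylcatechol) | Cc1ccc(O)c(O)c1 | starting material
2 | 3,4,6-tribromo-5-methylbenzene-1,2-diol | Cc1c(Br)c(O)c(O)c(Br)c1Br | intermediate
3 | 3,4,6-tribromo-5-methylcyclohexa-3,5-diene-1,2-dione | CC1=C(Br)C(=O)C(=O)C(Br)=C1Br | intermediate
4 | 2,3,5-tribromo-6-hydroxy-4-methylidenecyclohexa-2,5-dien-1-one | C=C1C(Br)=C(O)C(=O)C(Br)=C1Br | intermediate
5 | 3,4,6-tribromo-5-(hydroxymethyl)benzene-1,2-diol | OCc1c(Br)c(O)c(O)c(Br)c1Br | target

## Summary

Total step count: 2. Longest linear sequence: 2.

## Steps most likely to fail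

**Risk 1: step 2 (the proposed new step), tautomerisation stage.** Acetate may deprotonate the CH3 of 3 more slowly than water or acetate displaces a ring bromide of the quinone. In that case little 4 and little 5 would form.

The fallback uses only known chemistry. It sets out from 2 and returns at 5.
- 2 is acetylated with Ac2O and pyridine to 3,4,6-tribromo-5-methyl-1,2-phenylene diacetate F1.
- Wohl–Ziegler bromination (NBS, AIBN, PhCF3, reflux) gives 3,4,6-tribromo-5-(bromomethyl)-1,2-phenylene diacetate F2.
- NaOH (3.3 equiv) in THF/H2O under N2, followed by 1 M HCl, cleaves both acetates. The 4-hydroxybenzyl bromide solvolyses in the same pot to 5.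

**Risk 2: step 2, selectivity stage.** Redox exchange between 3 and product 5 could oxidise 5. Its quinone would then tautomerise to the aldehyde, leaving a mixture of 2, 5 and aldehyde.

The fallback changes the oxidation-level strategy. It sets out from 2 and returns at 5.
- 2 is taken on purpose to the aldehyde with DDQ (2.2 equiv) in dioxane/H2O. This is the known DDQ oxidation of 4-methylphenols to 4-hydroxybenzaldehydes, and it gives 2,3,6-tribromo-4,5-dihydroxybenzaldehyde F3.
- NaBH4 in EtOH at 0 °C reduces the aldehyde to 5.

**Risk 3: step 1.** The third bromination may stall. Excess Br2 may also oxidise the free catechol or start to brominate the side chain, giving mixtures that are hard to purify.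

The fallback removes the redox-active catechol during halogenation. It sets out from 1 and returns at 2.
- 1 is methylated (MeI, K2CO3, acetone) to 1,2-dimethoxy-4-methylbenzene F4.
- Br2 in excess with catalytic FeBr3 in CH2Cl2 at reflux gives 1,2,4-tribromo-5,6-dimethoxy-3-methylbenzene F5.
- BBr3 in CH2Cl2, −78 °C to rt, cleaves both methyl ethers to 2.

## Further compounds

F1 | step 2 | 3,4,6-tribromo-5-methyl-1,2-phenylene diacetate | Cc1c(Br)c(OC(C)=O)c(OC(C)=O)c(Br)c1Br
F2 | step 2 | 3,4,6-tribromo-5-(bromomethyl)-1,2-phenylene diacetate | BrCc1c(Br)c(OC(C)=O)c(OC(C)=O)c(Br)c1Br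
F3 | step 2 | 2,3,6-tribromo-4,5-dihydroxybenzaldehyde | O=Cc1c(Br)c(O)c(O)c(Br)c1Br
F4 | step 1 | 1,2-dimethoxy-4-methylbenzene | Cc1ccc(OC)c(OC)c1
F5 | step 1 | 1,2,4-tribromo-5,6-dimethoxy-3-methylbenzene | Cc1c(Br)c(OC)c(OC)c(Br)c1Br
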